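At the first reading of the red run, 8.00 h in, this flask held 61.4% of intermediate, and I asked what would have to be true for its peak to stand far above that reading.

- red: substrate 1.2 M; partner 0.90 equiv; the very flask that is asked about, followed so far
- flask: substrate 1.2 M; partner 0.900 equiv; time 15 d

red run (percent of the substrate charged)

| time / h | intermediate / % | target / % |
|---|---|---|
| 8.00 | 61.4 | 6.2 |
| 15.0 | 57.4 | 12.1 |
| 20.0 | 54.9 | 14.2 |
| 30.0 | 49.3 | 16.4 |

(standard deviation of a reading: 0.5 percentage points)



1. time, not beyond 15 d, at which the flask holds most intermediate
2. the amount of intermediate, in percent of the substrate charged, at that time
3. earliest time at which at least nineteen twentieths of that best amount are there, in d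
4. latest time at which they still are, in d

I assumed that each intermediate made costs one partner, and so I measured the flask by its partner yield, the intermediate at the first reading per partner charged: 68.2%. For the opposite outcome, a peak holding the whole partner charge as intermediate, this yield would have to reach one. The readings pointed the other way: from 8.00 h to 15.0 h the intermediate fell by 4 percentage points, more than the scatter of 0.5 points. I replaced the falling curve by its mean line from the first reading to the last and ran that line back to zero time, which gave a rough high estimate of 65.8%, a yield of 73.1%. So my own estimate put the best between the first reading and that figure, with the peak close to the first reading in time.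

The forecast put the best at 62% (range 60.5% to 65%) at 0.25 d, earlier than the first reading, with the band from 0.17 d to 0.52 d, and it warned: “This early side is inferred, not measured.”

The flask peaked at 0.361 d with 61.4% of intermediate, and the band ran from 0.207 d to 0.640 d.

    substrate + partner → intermediate + by-product (k = 0.396 /M/h)
    intermediate ⇌ target (K = 0.360, k = 0.0260 /h)
    intermediate ⇌ isomer of the product (K = 5.80, k = 0.0104 /h)
    partner + target → over-reaction product A (k = 0.137 /M/h)
    target → over-reaction product B (k = 2.87 × 10⁻⁵ /h)

At that best time this flask still held 15.5% of its partner, the limiting reagent, and the yield stood at 68.3%. On the neighbour charged with 0.360 equiv of partner, my yield gave a best of 24.6%, and that neighbour reached 28.3%.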